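(The data are calculated on assumed constants; scatter was added.)

In a one-step, one-way world with a steady drive, starting complex decays with a single time constant, down to nothing. These two runs do not.

| flask | starting complex | incoming ligand | remark | time |
|---|---|---|---|---|
| north-west | 0.27 M | 0.55 M | run made earlier |  |
| south-west | 0.27 M | 1.1 M | run made earlier |  |
| grey | 0.27 M | 0.410 M |  | 2.0 h |
| ochre | 0.27 M | 0.810 M |  | 2.0 h |

| run | time / min | starting complex / % | complex with one exchanged / % |
|---|---|---|---|
| north-west | 8.00 | 56.9 | 16.2 |
| north-west | 20.0 | 35.3 | 19.9 |
| north-west | 40.0 | 26.4 | 20.3 |
| north-west | 60.0 | 24.7 | 20.2 |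
| north-west | 80.0 | 25.3 | 19.7 |
| south-west | 8.00 | 27.8 | 20.2 |
| south-west | 20.0 | 5.3 | 16.1 |
| south-west | 40.0 | 3.4 | 11.5 |
| south-west | 60.0 | 3.5 | 10.5 |
| south-west | 80.0 | 4.4 | 8.1 |

(readings scatter by 0.3 percentage points)

- what has gone from starting complex into another species counts as reacted, even if it can come back

* part of the starting complex that has reacted at the end, grey
* part of the starting complex that has reacted at the end, ochre
* what raising the concentration of incoming ligand from its lowest to its highest value here does to the part of the starting complex that has reacted (changes below 5 percentage points count as none) (it falls / it rises / no change)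

Both runs stall: from 40.0 min on, you read starting complex near 25.3% in north-west and 4.4% in south-west. South-west, with twice the incoming ligand, shows 2.27 times the log-decay at 8.00 min. So treat the decay as first-order in starting complex under a drive that fades: the total decay exponent grows with the charge c of incoming ligand.

North-west gives 2.50 M⁻¹. This is the dose coefficient D: the log of the fall in starting complex at the stall, per molar of ligand charged. South-west reads 2.84 M⁻¹, so D is rough.

With starting complex charged as in these runs, I take the unreacted share at the stall as exp(−D·c). If the stall holds to 2.0 h, my reckoning gives 64.1% reacted for grey and 86.8% for ochre, so the part reacted rises.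

The forecast, reckoned another way, says 63% for grey and 89% for ochre, and it rises, holding that “two hours is long enough to get there”.

Grey gives 61.2% and ochre 88.3%; it rises, by 27 percentage points.

    starting complex + incoming ligand ⇌ leaving ligand + complex with one exchanged (K = 0.220, k = 0.00130 M⁻¹ s⁻¹)
    incoming ligand → decomposed reagent (k = 0.00100 s⁻¹)
    leaving ligand + starting complex ⇌ idle adduct, settled at all times (K = 1000 M⁻¹)
    complex with two exchanged + incoming ligand ⇌ leaving ligand + complex with three exchanged (K = 0.830, k = 0.00320 M⁻¹ s⁻¹)
    complex with one exchanged + incoming ligand ⇌ leaving ligand + complex with two exchanged (K = 0.950, k = 0.00170 M⁻¹ s⁻¹)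

Just after the start in grey, incoming ligand goes to decomposed reagent 2.9 times as fast as into the first exchange, forward step alone. At 2.00 h grey holds 0.072% of its incoming ligand against 39% of its starting complex, so the ligand is the limiting reagent, and grey's own end reads D as 2.31 M⁻¹.

Now take the neighbour of grey charged with 1.0 M of incoming ligand. D from north-west gives 91.8% reacted, and the computed flask gives 92.0%.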